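Everything rests on opening the ten-membered carbocycle at C3–C4. The C3 secondary carbinol sits on C4, the methyl-bearing carbon of the ring-cis C4=C5 olefin that flanks the C6/C7 lactone ring, and this allylic alcohol maps onto the addition of an alkenylmetal to an aldehyde. One Nozaki–Hiyama–Kishi reaction therefore forms the C3–C4 bond, the C3 stereocentre and the ring while sparing the α-methylene lactone, the C8 ester and the C1/C10 epoxide. Its precursor is the fully functionalised seco compound: a Z-alkenyl iodide at C4, a β,γ-epoxy aldehyde at C3 (unveiled immediately beforehand), the 6,7-cis lactone from an indium Barbier allylation, the C14 silyl ether and the (R)-2-methylbutanoate.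

Key step: step 18

Remark: germacrane locants C1–C15 of the target (C14 on C10, C15 on C4) are used for every intermediate; CIP letters quoted with these locants change with substituent priorities although the geometry does not, so the SMILES strings are decisive; the five numbered starting materials are taken as commercial.

Step 1
Reactants: 1 (R)-5-(hydroxymethyl)dihydrofuran-2(3H)-one
Product: 2 (R)-5-[(triethylsilyloxy)methyl]dihydrofuran-2(3H)-one
Conditions: Et3SiCl, imidazole, CH2Cl2, 0 °C
Reagents that add atoms: chlorotriethylsilane, CC[Si](Cl)(CC)CC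
Why: Routine silylation of a primary alcohol; the labile triethylsilyl group is chosen because a primary triethylsilyl ether can later be oxidised directly to the aldehyde beside the other silyl ethers, and the lactone carbon bearing it (C8) is not touched.

Step 2
Reactants: 2 (R)-5-[(triethylsilyloxy)methyl]dihydrofuran-2(3H)-one
Product: 4 diethyl [(5R)-2-oxo-5-[(triethylsilyloxy)methyl]tetrahydrofuran-3-yl]phosphonate (epimers at the phosphorus-bearing carbon), via enol phosphate 3 (not isolated)
Conditions: LiN(iPr)2 (1.1 equiv), THF, −78 °C; ClP(O)(OEt)2; then LiN(iPr)2 (2.2 equiv), −78 °C → rt; AcOH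
Reagents that add atoms: diethyl chlorophosphate, CCOP(=O)(Cl)OCC
Why: O-Phosphorylation of the lactone enolate followed by base-induced 1,3-phosphoryl migration (vinyl phosphate to α-phosphono carbonyl rearrangement) is a known one-flask entry to α-phosphono lactones; C8 is untouched and the new C10 centre is an inconsequential epimer mixture.

Step 3
Reactants: 5 3-[(4-methoxybenzyl)oxy]propan-1-ol
Product: 6 3-[(4-methoxybenzyl)oxy]propanal
Conditions: TEMPO (cat.), PhI(OAc)2, CH2Cl2, rt
Reagents that add atoms: none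
Why: Oxoammonium-mediated (TEMPO) oxidation of a primary alcohol stops at the aldehyde and leaves the p-methoxybenzyl ether alone.

Step 4
Reactants: 4 diethyl [(5R)-2-oxo-5-[(triethylsilyloxy)methyl]tetrahydrofuran-3-yl]phosphonate; 6 3-[(4-methoxybenzyl)oxy]propanal
Product: 7 (3E,5R)-3-[3-[(4-methoxybenzyl)oxy]propylidene]-5-[(triethylsilyloxy)methyl]dihydrofuran-2(3H)-one
Conditions: NaH, THF, 0 °C; then 6, 0 °C → rt
Reagents that add atoms: none
Why: Horner–Wadsworth–Emmons olefination of an α-phosphono lactone should favour the E-alkylidene lactone (C2 chain trans to the C14 carbonyl and cis to C9), the geometry that later becomes the C2/C9-cis epoxide; the minor Z isomer is removed by chromatography.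

Step 5
Reactants: 7 (3E,5R)-3-[3-[(4-methoxybenzyl)oxy]propylidene]-5-[(triethylsilyloxy)methyl]dihydrofuran-2(3H)-one
Product: 8 (2E)-2-[(2R)-2-hydroxy-3-(triethylsilyloxy)propyl]-5-[(4-methoxybenzyl)oxy]pent-2-en-1-ol
Conditions: i-Bu2AlH (4 equiv), CH2Cl2, −78 → 0 °C; aq. sodium potassium tartrate
Reagents that add atoms: none
Why: Exhaustive 1,2-reduction of the unsaturated lactone by the aluminium hydride gives the C14 allylic alcohol and frees the C8 hydroxyl without changing the olefin geometry or the ethers.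

Step 6
Reactants: 8 (2E)-2-[(2R)-2-hydroxy-3-(triethylsilyloxy)propyl]-5-[(4-methoxybenzyl)oxy]pent-2-en-1-ol
Product: 9 (2R)-1-[(2R,3R)-2-(hydroxymethyl)-3-[2-[(4-methoxybenzyl)oxy]ethyl]oxiran-2-yl]-3-(triethylsilyloxy)propan-2-ol
Conditions: Ti(OiPr)4 (0.2 equiv), D-(−)-diethyl tartrate (0.24 equiv), t-BuOOH, 4 Å MS, CH2Cl2, −20 °C
Reagents that add atoms: tert-butyl hydroperoxide, CC(C)(C)OO
Why: Sharpless asymmetric epoxidation of the 2,3-disubstituted E-allylic alcohol, in which the titanium–D-(−)-tartrate complex bound at O14 delivers oxygen to the face that gives the (1R,10R) epoxide under reagent control, syn addition keeping C2 and C9 cis, while the homoallylic C8 carbinol is a spectator.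

Step 7
Reactants: 9 (2R)-1-[(2R,3R)-2-(hydroxymethyl)-3-[2-[(4-methoxybenzyl)oxy]ethyl]oxiran-2-yl]-3-(triethylsilyloxy)propan-2-ol
Product: 11 tert-butyl[[(2R,3R)-2-[(2R)-2,3-bis(triethylsilyloxy)propyl]-3-[2-[(4-methoxybenzyl)oxy]ethyl]oxiran-2-yl]methoxy]dimethylsilane, via C14 mono-silyl ether 10 (not isolated)
Conditions: TBSCl (1.05 equiv), imidazole, DMF, 0 °C; then Et3SiCl, DMAP (cat.), rt
Reagents that add atoms: tert-butylchlorodimethylsilane, CC(C)(C)[Si](C)(C)Cl; chlorotriethylsilane, CC[Si](Cl)(CC)CC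
Why: Sequential chemoselective silylation in one flask, the primary C14 hydroxyl taking the robust tert-butyldimethylsilyl group first and the hindered secondary C8 hydroxyl then the more labile triethylsilyl group, chloride/imidazole conditions being mild enough for the epoxide.

Step 8
Reactants: 11 tert-butyl[[(2R,3R)-2-[(2R)-2,3-bis(triethylsilyloxy)propyl]-3-[2-[(4-methoxybenzyl)oxy]ethyl]oxiran-2-yl]methoxy]dimethylsilane
Product: 12 (2R)-3-[(2R,3R)-2-[(tert-butyldimethylsilyloxy)methyl]-3-[2-[(4-methoxybenzyl)oxy]ethyl]oxiran-2-yl]-2-(triethylsilyloxy)propanal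
Conditions: (COCl)2, DMSO, CH2Cl2, −78 → −40 °C; then iPr2NEt, −78 → 0 °C
Reagents that add atoms: none
Why: Swern oxidation in which the activated sulfoxide cleaves a primary triethylsilyl ether and oxidises it in the same flask, a known selectivity that spares secondary triethylsilyl and tert-butyldimethylsilyl ethers, while the hindered amine and low temperature protect C8 from epimerisation.

Step 9
Reactants: 12 (2R)-3-[(2R,3R)-2-[(tert-butyldimethylsilyloxy)methyl]-3-[2-[(4-methoxybenzyl)oxy]ethyl]oxiran-2-yl]-2-(triethylsilyloxy)propanal; 13 methyl acrylate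
Product: 14 methyl (4R)-5-[(2R,3R)-2-[(tert-butyldimethylsilyloxy)methyl]-3-[2-[(4-methoxybenzyl)oxy]ethyl]oxiran-2-yl]-3-hydroxy-2-methylidene-4-(triethylsilyloxy)pentanoate (both C7 epimers)
Conditions: quinuclidine (0.5 equiv), MeOH (1 equiv), neat 13, rt
Reagents that add atoms: none
Why: Morita–Baylis–Hillman reaction of the activated α-silyloxy aldehyde with the amine–acrylate zwitterion; the configuration of the new C7 carbinol is irrelevant because the next step erases it.

Step 10
Reactants: 14 methyl (4R)-5-[(2R,3R)-2-[(tert-butyldimethylsilyloxy)methyl]-3-[2-[(4-methoxybenzyl)oxy]ethyl]oxiran-2-yl]-3-hydroxy-2-methylidene-4-(triethylsilyloxy)pentanoate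
Product: 15 methyl (2Z,4R)-2-(bromomethyl)-5-[(2R,3R)-2-[(tert-butyldimethylsilyloxy)methyl]-3-[2-[(4-methoxybenzyl)oxy]ethyl]oxiran-2-yl]-4-(triethylsilyloxy)pent-2-enoate
Conditions: NBS, Me2S, CH2Cl2, 0 °C → rt
Reagents that add atoms: N-bromosuccinimide, O=C1CCC(=O)N1Br
Why: Corey–Kim-type activation of the allylic alcohol followed by SN2′ attack of bromide at the terminal methylene gives the thermodynamically preferred Z-2-(bromomethyl)enoate (C8 cis to CH2Br), the geometry needed for a syn allylation, under conditions free of strong acid.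

Step 11
Reactants: 16 but-2-yn-1-ol
Product: 18 (Z)-3-iodobut-2-en-1-ol, via cyclic alkenylalanate 17 (not isolated)
Conditions: NaAlH2(OCH2CH2OMe)2, THF, 0 °C → rt; then I2, −78 → 0 °C
Reagents that add atoms: iodine, [I][I]
Why: Hydroxyl-directed trans-hydroalumination places aluminium on the methyl-bearing carbon within a five-membered alanate, and iodinolysis with retention gives the Z-alkenyl iodide (future C4–C5 with C15).

Step 12
Reactants: 18 (Z)-3-iodobut-2-en-1-ol
Product: 19 (Z)-3-iodobut-2-enal
Conditions: MnO2, CH2Cl2, rt, dark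
Reagents that add atoms: none
Why: Allylic alcohol oxidation on MnO2 is neutral and keeps the labile Z-iodoalkene geometry; the aldehyde is used at once.

Step 13
Reactants: 15 methyl (2Z,4R)-2-(bromomethyl)-5-[(2R,3R)-2-[(tert-butyldimethylsilyloxy)methyl]-3-[2-[(4-methoxybenzyl)oxy]ethyl]oxiran-2-yl]-4-(triethylsilyloxy)pent-2-enoate; 19 (Z)-3-iodobut-2-enal
Product: 22 6,7-cis α-methylene-γ-butyrolactone (locants 6R,7S,8R,1R,10R; 8-O-triethylsilyl; 14-O-tert-butyldimethylsilyl; 3-O-p-methoxybenzyl; Z-C4 iodide), via allylindium dibromide 20 (not isolated), via hydroxy ester 21 (not isolated)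
Conditions: In powder, NH4Cl, THF/H2O (3:1), rt; then PPTS (cat.), 5 Å MS, ClCH2CH2Cl, 60 °C
Reagents that add atoms: none
Why: Indium Barbier 2-(alkoxycarbonyl)allylation in which the allylindium reacts at C7 through a closed six-membered chair transition state with C8 axial (Z reagent) and the iodoalkenyl group of the aldehyde equatorial (syn adduct, hence the 6,7-cis lactone after acid-catalysed closure on the only free hydroxyl), while allylic 1,3-strain keeps H8 in the plane of C7=C11 so that the aldehyde should approach anti to the C9 chain and gauche to the small non-chelating silyloxy oxygen, which sets C6 and C7 relative to C8 as in the target.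

Step 14
Reactants: 22 6,7-cis α-methylene-γ-butyrolactone (8-O-triethylsilyl)
Product: 23 8-hydroxy lactone (locants 6R,7R,8R,1R,10R; 14-O-tert-butyldimethylsilyl; 3-O-p-methoxybenzyl; Z-C4 iodide)
Conditions: HF·pyridine, pyridine, THF, 0 °C
Reagents that add atoms: none
Why: Buffered fluoride desilylation removes the secondary triethylsilyl ether much faster than the neopentyl-type primary tert-butyldimethylsilyl ether, and the cold weakly acidic medium should leave the epoxide intact and give no time for acyl migration of the lactone to O8.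

Step 15
Reactants: 23 8-hydroxy lactone; 24 (R)-2-methylbutanoic acid
Product: 25 8-O-[(2R)-2-methylbutanoyl] lactone (locants 6R,7R,8R,1R,10R; 14-O-tert-butyldimethylsilyl; 3-O-p-methoxybenzyl; Z-C4 iodide)
Conditions: DCC, DMAP (cat.), CH2Cl2, 0 °C → rt
Reagents that add atoms: none
Why: Steglich esterification acylates O8 without breaking a bond at C8 or at the α-carbon of the acid, so both configurations are retained.

Step 16
Reactants: 25 8-O-[(2R)-2-methylbutanoyl] lactone (3-O-p-methoxybenzyl)
Product: 26 C3 primary alcohol (locants 6R,7R,8R,1R,10R; 14-O-tert-butyldimethylsilyl; Z-C4 iodide)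
Conditions: DDQ, CH2Cl2/pH 7 buffer (10:1), 0 °C
Reagents that add atoms: none
Why: Oxidative cleavage of the p-methoxybenzyl ether by DDQ under buffered biphasic conditions, to which the alkenyl iodide, epoxide, esters, enoate and silyl ether are inert.

Step 17
Reactants: 26 C3 primary alcohol
Product: 27 seco iodo-aldehyde (locants 1R,6R,7R,8R,10R; C3 aldehyde; Z-C4 iodide; 14-O-tert-butyldimethylsilyl; 8-O-(2R)-2-methylbutanoyl)
Conditions: Dess–Martin periodinane, NaHCO3, CH2Cl2, 0 °C → rt; used crude
Reagents that add atoms: none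
Why: Dess–Martin oxidation under bicarbonate buffer gives the β,γ-epoxy aldehyde without acid or base strong enough to open the epoxide through the enol, and the aldehyde is carried on without chromatography.

Step 18
Reactants: 27 seco iodo-aldehyde
Product: 29 14-O-tert-butyldimethylsilyl macrocycle (locants 1R,3S,6S,7R,8R,10R; 4Z), via alkenylchromium dichloride 28 (not isolated)
Conditions: CrCl2 (10 equiv), NiCl2 (cat.), degassed DMSO, rt, 0.003 M, slow addition of 27
Reagents that add atoms: none
Why: CrCl2 reduces NiCl2 to zerovalent nickel, which inserts into the C4–I bond with retention of the Z geometry; transmetalation to trivalent chromium gives 28, which adds to the chromium-bound C3 aldehyde to give the chromium alkoxide of 29. The closest known reaction type is the intramolecular Nozaki–Hiyama–Kishi coupling of iodoalkene aldehydes used to close medium and large carbocycles. The one ring formed is the ten-membered carbocycle C1–C10, closed in a 10-exo-trig mode (C4 attacks the exocyclic C3=O) at high dilution. The new C3 stereocentre is set by the conformation of the closing chain, which is bent by three rigid elements (the Z-C4=C5 bond, the cis-fused lactone at C6/C7 and the C2/C9-cis epoxide); closure with the chromium-bound oxygen outside the forming ring and the C3–H turned inward should give the 3S alcohol, although this face selectivity is the least certain point of the route, since acyclic 1,3-induction from the epoxide oxygen would favour the other face. The step also needs chemoselectivity for the aldehyde over the lactone, ester, enoate and epoxide, which the low basicity and nucleophilicity of the alkenylchromium secure, and it needs cyclisation to outrun oligomerisation, which the preorganised chain and slow addition secure.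

Step 19
Reactants: 29 14-O-tert-butyldimethylsilyl macrocycle
Product: 30 CNP0356520.2, (1R,3S,6S,7R,8R,10R,4Z)-1,10-epoxy-3,14-dihydroxy-8-[(2R)-2-methylbutanoyloxy]germacra-4,11(13)-dien-12,6-olide
Conditions: HF·pyridine, pyridine, THF, 0 °C → rt
Reagents that add atoms: none
Why: Pyridine-buffered fluoride desilylation frees the primary C14 hydroxyl without opening the adjacent epoxide or touching the esters, the enoate or the allylic alcohol.

Compound list
1 | (R)-5-(hydroxymethyl)dihydrofuran-2(3H)-one | OC[C@H]1CCC(=O)O1 | starting material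
2 | (R)-5-[(triethylsilyloxy)methyl]dihydrofuran-2(3H)-one | CC[Si](CC)(CC)OC[C@H]1CCC(=O)O1 | intermediate
3 | diethyl (5R)-5-[(triethylsilyloxy)methyl]-4,5-dihydrofuran-2-yl phosphate (enol phosphate) | CCOP(=O)(OCC)OC1=CC[C@H](CO[Si](CC)(CC)CC)O1 | intermediate
4 | diethyl [(5R)-2-oxo-5-[(triethylsilyloxy)methyl]tetrahydrofuran-3-yl]phosphonate (epimers at the phosphorus-bearing carbon) | CCOP(=O)(OCC)C1C[C@H](CO[Si](CC)(CC)CC)OC1=O | intermediate
5 | 3-[(4-methoxybenzyl)oxy]propan-1-ol | COc1ccc(COCCCO)cc1 | starting material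
6 | 3-[(4-methoxybenzyl)oxy]propanal | COc1ccc(COCCC=O)cc1 | intermediate
7 | (3E,5R)-3-[3-[(4-methoxybenzyl)oxy]propylidene]-5-[(triethylsilyloxy)methyl]dihydrofuran-2(3H)-one | O=C1O[C@@H](CO[Si](CC)(CC)CC)C/C1=C\CCOCc1ccc(OC)cc1 | intermediate
8 | (2E)-2-[(2R)-2-hydroxy-3-(triethylsilyloxy)propyl]-5-[(4-methoxybenzyl)oxy]pent-2-en-1-ol | OC/C(C[C@@H](O)CO[Si](CC)(CC)CC)=C/CCOCc1ccc(OC)cc1 | intermediate
9 | (2R)-1-[(2R,3R)-2-(hydroxymethyl)-3-[2-[(4-methoxybenzyl)oxy]ethyl]oxiran-2-yl]-3-(triethylsilyloxy)propan-2-ol | OC[C@@]1(C[C@@H](O)CO[Si](CC)(CC)CC)O[C@@H]1CCOCc1ccc(OC)cc1 | intermediate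
10 | (2R)-1-[(2R,3R)-2-[(tert-butyldimethylsilyloxy)methyl]-3-[2-[(4-methoxybenzyl)oxy]ethyl]oxiran-2-yl]-3-(triethylsilyloxy)propan-2-ol (C14 mono-silyl ether) | CC(C)(C)[Si](C)(C)OC[C@@]1(C[C@@H](O)CO[Si](CC)(CC)CC)O[C@@H]1CCOCc1ccc(OC)cc1 | intermediate
11 | tert-butyl[[(2R,3R)-2-[(2R)-2,3-bis(triethylsilyloxy)propyl]-3-[2-[(4-methoxybenzyl)oxy]ethyl]oxiran-2-yl]methoxy]dimethylsilane | CC(C)(C)[Si](C)(C)OC[C@@]1(C[C@@H](O[Si](CC)(CC)CC)CO[Si](CC)(CC)CC)O[C@@H]1CCOCc1ccc(OC)cc1 | intermediate
12 | (2R)-3-[(2R,3R)-2-[(tert-butyldimethylsilyloxy)methyl]-3-[2-[(4-methoxybenzyl)oxy]ethyl]oxiran-2-yl]-2-(triethylsilyloxy)propanal | CC(C)(C)[Si](C)(C)OC[C@@]1(C[C@@H](O[Si](CC)(CC)CC)C=O)O[C@@H]1CCOCc1ccc(OC)cc1 | intermediate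
13 | methyl acrylate | C=CC(=O)OC | starting material
14 | methyl (4R)-5-[(2R,3R)-2-[(tert-butyldimethylsilyloxy)methyl]-3-[2-[(4-methoxybenzyl)oxy]ethyl]oxiran-2-yl]-3-hydroxy-2-methylidene-4-(triethylsilyloxy)pentanoate (both C7 epimers) | CC(C)(C)[Si](C)(C)OC[C@@]1(C[C@@H](O[Si](CC)(CC)CC)C(O)C(=C)C(=O)OC)O[C@@H]1CCOCc1ccc(OC)cc1 | intermediate
15 | methyl (2Z,4R)-2-(bromomethyl)-5-[(2R,3R)-2-[(tert-butyldimethylsilyloxy)methyl]-3-[2-[(4-methoxybenzyl)oxy]ethyl]oxiran-2-yl]-4-(triethylsilyloxy)pent-2-enoate | CC(C)(C)[Si](C)(C)OC[C@@]1(C[C@@H](O[Si](CC)(CC)CC)/C=C(\CBr)C(=O)OC)O[C@@H]1CCOCc1ccc(OC)cc1 | intermediate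
16 | but-2-yn-1-ol | CC#CCO | starting material
17 | sodium 2,2-bis(2-methoxyethoxy)-3-methyl-2,5-dihydro-1,2-oxaaluminol-2-uide (cyclic alkenylalanate) | [Na+].CC1=CCO[Al-]1(OCCOC)OCCOC | intermediate
18 | (Z)-3-iodobut-2-en-1-ol | I/C(C)=C\CO | intermediate
19 | (Z)-3-iodobut-2-enal | I/C(C)=C\C=O | intermediate
20 | allylindium dibromide from 15 (indium on C13, C7=C11 retained, simplest formulation) | CC(C)(C)[Si](C)(C)OC[C@@]1(C[C@@H](O[Si](CC)(CC)CC)/C=C(\C[In](Br)Br)C(=O)OC)O[C@@H]1CCOCc1ccc(OC)cc1 | intermediate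
21 | syn hydroxy ester (locants 6R,7S,8R,1R,10R): methyl ester at C12, free 6-OH, C11=C13 methylidene, Z-C4 iodide, 8-O-triethylsilyl, 14-O-tert-butyldimethylsilyl, 3-O-p-methoxybenzyl | CC(C)(C)[Si](C)(C)OC[C@@]1(C[C@@H](O[Si](CC)(CC)CC)[C@H]([C@@H](O)/C=C(/C)I)C(=C)C(=O)OC)O[C@@H]1CCOCc1ccc(OC)cc1 | intermediate
22 | 6,7-cis α-methylene-γ-butyrolactone (locants 6R,7S,8R,1R,10R): 8-O-triethylsilyl, 14-O-tert-butyldimethylsilyl, 3-O-p-methoxybenzyl, Z-C4 iodide | CC(C)(C)[Si](C)(C)OC[C@@]1(C[C@@H](O[Si](CC)(CC)CC)[C@H]2C(=C)C(=O)O[C@H]2/C=C(/C)I)O[C@@H]1CCOCc1ccc(OC)cc1 | intermediate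
23 | 8-hydroxy lactone (locants 6R,7R,8R,1R,10R): 14-O-tert-butyldimethylsilyl, 3-O-p-methoxybenzyl, Z-C4 iodide | CC(C)(C)[Si](C)(C)OC[C@@]1(C[C@@H](O)[C@H]2C(=C)C(=O)O[C@H]2/C=C(/C)I)O[C@@H]1CCOCc1ccc(OC)cc1 | intermediate
24 | (R)-2-methylbutanoic acid | CC[C@@H](C)C(=O)O | starting material
25 | 8-O-[(2R)-2-methylbutanoyl] lactone (locants 6R,7R,8R,1R,10R): 14-O-tert-butyldimethylsilyl, 3-O-p-methoxybenzyl, Z-C4 iodide | CC(C)(C)[Si](C)(C)OC[C@@]1(C[C@@H](OC(=O)[C@H](C)CC)[C@H]2C(=C)C(=O)O[C@H]2/C=C(/C)I)O[C@@H]1CCOCc1ccc(OC)cc1 | intermediate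
26 | C3 primary alcohol (locants 6R,7R,8R,1R,10R): 14-O-tert-butyldimethylsilyl, 8-O-(2R)-2-methylbutanoyl, Z-C4 iodide | CC(C)(C)[Si](C)(C)OC[C@@]1(C[C@@H](OC(=O)[C@H](C)CC)[C@H]2C(=C)C(=O)O[C@H]2/C=C(/C)I)O[C@@H]1CCO | intermediate
27 | seco iodo-aldehyde (locants 1R,6R,7R,8R,10R): C3 aldehyde, Z-C4 iodide, 6,7-cis lactone, 8-O-(2R)-2-methylbutanoyl, 14-O-tert-butyldimethylsilyl | O=CC[C@H]1O[C@@]1(CO[Si](C)(C)C(C)(C)C)C[C@@H](OC(=O)[C@H](C)CC)[C@H]1C(=C)C(=O)O[C@H]1/C=C(/C)I | intermediate
28 | alkenylchromium dichloride from 27 (chromium on C4 in place of iodine, Z retained) | O=CC[C@H]1O[C@@]1(CO[Si](C)(C)C(C)(C)C)C[C@@H](OC(=O)[C@H](C)CC)[C@H]1C(=C)C(=O)O[C@H]1/C=C(/C)[Cr](Cl)Cl | intermediate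
29 | 14-O-tert-butyldimethylsilyl ether of the target (1R,3S,6S,7R,8R,10R; 4Z) | C=C1C(=O)O[C@H]2/C=C(/C)[C@@H](O)C[C@H]3O[C@@]3(CO[Si](C)(C)C(C)(C)C)C[C@@H](OC(=O)[C@H](C)CC)[C@@H]12 | intermediate
30 | CNP0356520.2, (1R,3S,6S,7R,8R,10R,4Z)-1,10-epoxy-3,14-dihydroxy-8-[(2R)-2-methylbutanoyloxy]germacra-4,11(13)-dien-12,6-olide | C=C1C(=O)O[C@H]2/C=C(/C)[C@@H](O)C[C@H]3O[C@@]3(CO)C[C@@H](OC(=O)[C@H](C)CC)[C@@H]12 | target

Total step count: 19. Longest linear sequence: 16 steps (1, 2, 4–10, 13–19, from lactone 1); steps 3, 11 and 12 are side branches.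

Steps most likely to fail

Step 18. The ring closure may attack the wrong face of the C3 aldehyde, or both faces, because the macrocyclic transition state has to override the acyclic 1,3-bias from the epoxide oxygen. The fallback sets out from 27: the closure is run without regard to face selectivity, and the mixture of 29 and its (3R)-epimer F1 is oxidised with Dess–Martin periodinane to the C3 enone F2. F2 is then reduced by Corey–Bakshi–Shibata reduction with the (R)-methyl oxazaborolidine and catecholborane at −78 °C, where the alkenyl side acts as the large group and reagent control should give 3S. The detour comes back to the route at 29.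

Step 13. The allylindium may show poor facial selectivity with respect to the C8 stereocentre, or leak from syn to anti, giving diastereomeric lactones. The fallback sets out from 15 and 19 and hands control of C6/C7 to a catalyst. It is an asymmetric Nozaki–Hiyama allylation with catalytic CrCl2 and a chiral bis(oxazolinyl)carbazole ligand, Mn powder as terminal reductant and Me3SiCl in THF. It gives the trimethylsilyl ether of hydroxy ester 21, F3, which is desilylated with KF on work-up and lactonised with PPTS as in step 13. The detour comes back to the route at 22.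

Step 9. The hindered α-silyloxy aldehyde may convert slowly, and prolonged contact with the amine may erode C8 by enolisation or move the silyl group. The fallback sets out from 12 and replaces the amine-catalysed reaction by vinylalumination. Methyl propiolate is hydroaluminated with i-Bu2AlH in the presence of HMPA to the α-(methoxycarbonyl)vinylalane, which should add to 12 at 0 °C within hours. This gives 14 directly, so the detour comes back to the route at 14 and makes no compound outside the list (F0).

Further compounds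
F1 | step 18 | (3R)-epimer of 29 | C=C1C(=O)O[C@H]2/C=C(/C)[C@H](O)C[C@H]3O[C@@]3(CO[Si](C)(C)C(C)(C)C)C[C@@H](OC(=O)[C@H](C)CC)[C@@H]12
F2 | step 18 | C3 ketone (enone) of 29 | C=C1C(=O)O[C@H]2/C=C(/C)C(=O)C[C@H]3O[C@@]3(CO[Si](C)(C)C(C)(C)C)C[C@@H](OC(=O)[C@H](C)CC)[C@@H]12
F3 | step 13 | 6-O-trimethylsilyl ether of hydroxy ester 21 | CC(C)(C)[Si](C)(C)OC[C@@]1(C[C@@H](O[Si](CC)(CC)CC)[C@H]([C@@H](O[Si](C)(C)C)/C=C(/C)I)C(=C)C(=O)OC)O[C@@H]1CCOCc1ccc(OC)cc1
F0 | step 9 | none | none
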